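A small charge of Wa is what separates the two earlier runs, while Qa and Eb stand alike in both. The next flask therefore has to answer one question: what does more Wa buy?

| flask | Qa | Eb | Wa | remark | time |
|---|---|---|---|---|---|
| north | 2 M | 0.80 equiv | 4.4 mol% | run made earlier |  |
| east | 2 M | 0.80 equiv | 6.6 mol% | run made earlier |  |
| flask | 2.0 M | 0.800 equiv | 8.8 mol% |  | 6.0 h |

- north (time / h: Uj / %): 0.417: 4.3; 1.33: 13.3; 2.00: 16.0; 3.00: 22.2; 5.00: 30.2; 6.00: 33.9
- east (time / h: Uj / %): 0.500: 7.7; 0.833: 10.3; 1.33: 16.1; 2.00: 20.3; 4.00: 33.7; 6.00: 40.7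

(readings scatter by 1 percentage point)

1. amount of Uj in percent of the Qa charged, at 20 min, 1.5 h and 6.0 h

1. At 6.0 h, the north run reads 33.9% of Uj and the east run 40.7%.

2. Radicals enter in proportion to c_Wa, and Ym pairs off at a rate in c_Ym squared. If c_Ym is frozen where the two balance (a quasi-steady state), c_Ym goes as the root of c_Wa, and the making of Uj, at a given c_Qa, goes with it.

3. This reckoning therefore divides ln(1/(1 − y)), with y the Uj fraction at 6.0 h, by the root of the Wa loading. The north run gives 1.97 and the east run 2.03, a gap that a scatter of 1 percentage point can produce. Their mean is the root yield 2.00.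

4. Twice the north loading multiplies that logarithm by 1.41, less than the doubling. For the flask, this reckoning with the root yield then gives 44.7% of Uj at 6.0 h.

5. The forecast, “as expected for chain termination by 2 Ym”, stands at 5.2%, 19.5% and 45%.

6. Decision: charge 8.8 mol% of Wa and leave Qa and Eb as they were. The test is the root yield of this flask against the earlier value: a gap beyond the scatter counts against the root law and the forecast.

    Wa → 2 Jo (k = 0.00258 min⁻¹)
    Qa + Jo → Dw + Ky (k = 4.98 × 10⁵ L mol⁻¹ min⁻¹)
    Eb + Ky ⇌ Uj + Ym (K = 0.951, k = 60000 L mol⁻¹ min⁻¹)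
    Qa + Ym → Zo + Ky (k = 23200 L mol⁻¹ min⁻¹)
    2 Ym → Gy (k = 6.40 × 10⁸ L mol⁻¹ s⁻¹)
    Uj ⇌ Dx (K = 0.316, k = 0.00470 min⁻¹)

The flask gives 5.48%, 19.6% and 46.1% of Uj, and its root yield at 6.0 h is 2.08, against 2.00 from the earlier runs. At 2.09 h, the flask makes Ym 1.00 times as fast as it uses it up, each step taken net. Meanwhile c_Ym slips from 1.04 × 10⁻⁷ M at 0.600 h to 6.83 × 10⁻⁸ M at 6.00 h, as Wa falls from 91.1% to 39.5% of its charge.

The data stem from a simulated flask with made-up constants, noise included.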